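The data were generated by integration for an exercise; scatter was added.

66.0 product molecules per catalyst is the number I start from: it is what north's charge can pay for.

the same everywhere: catalyst 0.5 mol%

| run | substrate | partner | temperature | remark | time |
|---|---|---|---|---|---|
| grey | 0.050 M | 0.21 equiv | 45 °C | run made earlier |  |
| teal | 0.050 M | 1.2 equiv | 60 °C | run made earlier |  |
| violet | 0.10 M | 1.3 equiv | 45 °C | run made earlier |  |
| south | 0.050 M | 1.30 equiv |  | at 50 °C until 6.0 h, from then on at 70 °C | 12 h |
| north | 0.15 M | 0.330 equiv |  | at 70 °C throughout | 12 h |

- amounts and yields of target count crystals too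
- given per volume of solution although it is solid: crystals
- what may be going on: substrate + partner <-> isomer of the product; crystals <-> target; substrate + partner -> uncatalysed product; catalyst + target -> catalyst + over-reaction product; substrate + partner <-> target; target + catalyst <-> isomer of the product + catalyst
- where the amount of substrate changes, what is given in equivalents or mol% on it follows

Each molecule of target, isomer or uncatalysed product takes one substrate and one partner, and over-reaction product comes from target. So I count the product ceiling, the scarcer charge over the catalyst charge. It is a ceiling on product and not a count of catalyst turnovers, for the steps from substrate and partner stand without catalyst. In north the limiting reagent is partner, at 0.330 equiv. South is short of substrate instead, so its ceiling is 200. But the two flasks can hold nearly the same product per litre, 0.0495 M in north against 0.050 M in south, and [catalyst] in north is 3.00 times that in south.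

- grey (time / h: target / %, isomer of the product / %): 0.333: 1.2, 0.3; 1.00: 0, 0; 1.50: 1.5, 1.7; 2.50: 3.7, 2.8; 4.00: 3.1, 3.7; 5.00: 2.0, 2.9; 6.00: 5.4, 1.6
- teal (time / h: target / %, isomer of the product / %): 0.333: 8.1, 4.7; 0.417: 8.6, 3.6; 0.667: 13.3, 9.1; 1.00: 15.4, 11.2; 1.50: 19.7, 17.4; 2.50: 24.2, 17.4; 4.00: 29.7, 21.6
- violet (time / h: target / %, isomer of the product / %): 0.500: 7.0, 4.3; 1.50: 15.5, 9.7; 3.00: 23.6, 14.7; 4.00: 27.7, 16.3; 6.00: 32.5, 18.2

(scatter of a reading: 1 percentage point)

Target over isomer reads about 1.79 at the end of violet, and lower at the end of teal, about 1.37. But violet stands at 45 °C with 0.10 M of substrate and teal at 60 °C with 0.050 M, so these two readings don't part heat from concentration. North stands at 70 °C from the start, while south waits at 50 °C until 6.0 h. The catalysed steps on target run faster per dissolved target in north than in south, so I commit to south, by more than the margin.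

- the winner by share of target in all that became target or isomer of the product or uncatalysed product or over-reaction product; "neither" if no more than 2 percentage points parts them (south / north / neither)
- share of target in all that became target or isomer of the product or uncatalysed product or over-reaction product, south
- share of target in all that became target or isomer of the product or uncatalysed product or over-reaction product, north

The forecast also says south, with 52% for south against 46% for north, and holds that “The uncatalysed product is unseen and probably small”.

The simulation gives south, with 44.5% for south against 38.2% for north.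

    substrate + partner ⇌ isomer of the product (K = 47.1 M⁻¹, k = 0.0188 M⁻¹ min⁻¹, Ea = 85.0 kJ mol⁻¹, ΔH = 14.0 kJ mol⁻¹)
    crystals ⇌ target, rate k2*(cs2 - [target]) while solid is left; crystals form when [target] > cs2 (solubility = 0.670 mM, k = 0.0324 min⁻¹)
    substrate + partner → uncatalysed product (k = 0.0178 M⁻¹ min⁻¹, Ea = 67.0 kJ mol⁻¹)
    catalyst + target → catalyst + over-reaction product (k = 3.43 M⁻¹ min⁻¹, Ea = 49.0 kJ mol⁻¹)
    substrate + partner ⇌ target (K = 15.4 M⁻¹, k = 0.0336 M⁻¹ min⁻¹, Ea = 76.0 kJ mol⁻¹, ΔH = −17.0 kJ mol⁻¹)
    target + catalyst ⇌ isomer of the product + catalyst, rate k6*[catalyst]*[target] forward; the back reaction follows from the equilibrium constant (k = 4.51 M⁻¹ min⁻¹, Ea = 73.0 kJ mol⁻¹)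
    (constants at 50 °C)

Neither flask is at rest at 12.0 h. South has reached 180 of its ceiling of 200, with uncatalysed product at 28.4%. North has reached 65.2 of its 66.0, with partner down to 1.21%. At 120 h the counts stand at 194 in south and 66.0 in north, yet the products have changed places. South, left ten times as long, holds 70.7% uncatalysed product and 21.2% over-reaction product, and its share of target is 0.576%. North's share of target, left ten times as long, is 0.00792%.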